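**Plan**
- Retrosynthesis: cut the C8–O ester (side-chain acid 25), the C11–C12 bond (alkoxycarbonylation of a C7 ethynyl group), C7–C11 (acetylide opening of a 7,8-epoxide), C10=C14 (ketone methylenation), and then both ring A bonds C5–C6 and C2–C3 together.
- Enabling feature: in ring A the allyl unit C3–C4(C15)=C5 sits between C2 and C6, and both are attached to C1, which is alpha to C10. With C10 as a ketone, ring B is a 2-(acetoxymethyl)cyclohex-2-enone: C6 (enone beta-carbon) and C2 (acetoxymethyl carbon) form a 1,3-dielectrophile that matches a 2-substituted 1,3-bis(silyl)propene as 1,3-dinucleophile.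
- Forward order: ring B first (enone acetate 7 from an enantiopure arene cis-dihydrodiol), ring A annulated onto it in one operation, then C14, the trans-diaxial C7/C8 pair, the C8 ester, the acrylic acid and deprotection.
- Stereochemistry: C8 is a diol carbon of 1 and is never touched. Its cis-fused acetonide directs the annulation to the opposite face (C6), enolate protonation gives the trans ring fusion (C1), and C7 is set by diol → epoxide → trans-diaxial opening. The side-chain centre comes from D-glyceraldehyde acetonide.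

Key step: step 9

Remark: locants follow the cadinane skeleton of the target (C1/C6 ring fusion; ring A = C1–C6 with C15 on C4; ring B = C1, C6–C10 with C11(C12, C13) on C7, oxygen on C8, C14 on C10).

**Route**

Step 1
Reactants: 1 (1S,2S)-3-bromocyclohexa-3,5-diene-1,2-diol
Product: 2 (3aS,7aS)-4-bromo-2,2-dimethyl-3a,7a-dihydro-1,3-benzodioxole
Conditions: 2,2-dimethoxypropane, p-TsOH (cat.), acetone, 0 °C → rt
Reagents that add atoms: 2,2-dimethoxypropane, COC(C)(C)OC
Why: Acid-catalysed transketalisation of the cis-diol should give the cis-fused acetonide without touching either stereocentre.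

Step 2
Reactants: 2 (3aS,7aS)-4-bromo-2,2-dimethyl-3a,7a-dihydro-1,3-benzodioxole
Product: 3 (3aS,7aS)-4-bromo-2,2-dimethyl-3a,6,7,7a-tetrahydro-1,3-benzodioxole
Conditions: KO2CN=NCO2K, AcOH, MeOH, 0 °C → rt
Reagents that add atoms: none
Why: Diimide reduction (syn hydrogen transfer) should saturate the unhindered disubstituted C=C much faster than the bromine-bearing one, a selectivity typical of halodiene acetonides.

Step 3
Reactants: 3 (3aS,7aS)-4-bromo-2,2-dimethyl-3a,6,7,7a-tetrahydro-1,3-benzodioxole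
Product: 4 (3aS,7aR)-2,2-dimethyl-3a,4,5,7a-tetrahydro-1,3-benzodioxole
Conditions: Bu3SnH, AIBN (cat.), toluene, 85 °C
Reagents that add atoms: none
Why: Radical-chain hydrodebromination of the vinyl bromide (tin hydride reduction) should leave the alkene and both stereocentres untouched.

Step 4
Reactants: 4 (3aS,7aR)-2,2-dimethyl-3a,4,5,7a-tetrahydro-1,3-benzodioxole
Product: 5 (3aS,7aR)-2,2-dimethyl-3a,7a-dihydro-1,3-benzodioxol-5(4H)-one
Conditions: t-BuOOH (5 equiv), Pd(OH)2 on carbon (5 mol %), K2CO3, CH2Cl2, 0 °C → rt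
Reagents that add atoms: tert-butyl hydroperoxide, CC(C)(C)OO
Why: Palladium-catalysed allylic C–H oxidation should convert the only allylic CH2 (C10) into the enone carbonyl, since the other allylic position is oxygenated and hindered; no stereocentre is affected.

Step 5
Reactants: 5 (3aS,7aR)-2,2-dimethyl-3a,7a-dihydro-1,3-benzodioxol-5(4H)-one
Product: 6 (3aS,7aR)-6-(hydroxymethyl)-2,2-dimethyl-3a,7a-dihydro-1,3-benzodioxol-5(4H)-one
Conditions: 37% aq. HCHO, imidazole (0.5 equiv), THF/H2O, rt
Reagents that add atoms: formaldehyde, C=O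
Why: Morita–Baylis–Hillman hydroxymethylation: imidazole adds reversibly to the enone beta-carbon and the enolate traps formaldehyde at C1, under conditions mild enough for the beta-alkoxy ketone.

Step 6
Reactants: 6 (3aS,7aR)-6-(hydroxymethyl)-2,2-dimethyl-3a,7a-dihydro-1,3-benzodioxol-5(4H)-one
Product: 7 [(3aS,7aR)-2,2-dimethyl-5-oxo-3a,4,5,7a-tetrahydro-1,3-benzodioxol-6-yl]methyl acetate
Conditions: Ac2O, pyridine, DMAP (cat.), CH2Cl2, 0 °C
Reagents that add atoms: acetic anhydride, CC(=O)OC(C)=O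
Why: Standard O-acetylation turns the allylic alcohol into the leaving group needed for the annulation.

Step 7
Reactants: 8 3-(trimethylsilyl)prop-2-yn-1-ol; 9 (trimethylsilyl)methylmagnesium chloride (2.5 equiv)
Product: 11 (Z)-3-(trimethylsilyl)-2-[(trimethylsilyl)methyl]prop-2-en-1-ol, via magnesium chelate 10 (not isolated)
Conditions: CuI (10 mol %), THF, 0 °C → reflux; aq. NH4Cl
Reagents that add atoms: none
Why: Copper-catalysed anti-carbomagnesiation of a propargylic alcohol: the magnesium alkoxide directs magnesium to the silyl-bearing alkyne carbon and CH2SiMe3 to the carbon next to CH2OH, and protonolysis of the chelate gives the (Z)-alkene.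

Step 8
Reactants: 11 (Z)-3-(trimethylsilyl)-2-[(trimethylsilyl)methyl]prop-2-en-1-ol
Product: 12 (Z)-tert-butyl({3-(trimethylsilyl)-2-[(trimethylsilyl)methyl]prop-2-en-1-yl}oxy)diphenylsilane
Conditions: t-BuPh2SiCl, imidazole, CH2Cl2, rt
Reagents that add atoms: tert-butyl(chloro)diphenylsilane, CC(C)(C)[Si](Cl)(c1ccccc1)c1ccccc1
Why: Silylation of the primary alcohol gives an ether that should tolerate TiCl4 and the aqueous acid used later.

Step 9
Reactants: 7 [(3aS,7aR)-2,2-dimethyl-5-oxo-3a,4,5,7a-tetrahydro-1,3-benzodioxol-6-yl]methyl acetate; 12 (Z)-tert-butyl({3-(trimethylsilyl)-2-[(trimethylsilyl)methyl]prop-2-en-1-yl}oxy)diphenylsilane (1.2 equiv)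
Product: 14 (3aS,5aS,9aS,9bR)-8-{[(tert-butyldiphenylsilyl)oxy]methyl}-2,2-dimethyl-3a,5a,6,7,9a,9b-hexahydronaphtho[1,2-d][1,3]dioxol-5(4H)-one, via 2-methylene ketone 13 (not isolated)
Conditions: TiCl4 (2.2 equiv), 2,6-di-tert-butyl-4-methylpyridine (0.3 equiv), CH2Cl2, −78 → −40 °C; sat. aq. NaHCO3
Reagents that add atoms: none
Why: Proposed new method: a Lewis acid-triggered formal [3+3] annulation in which 12 acts as a 1,3-dinucleophile and the Morita–Baylis–Hillman acetate 7 as a 1,3-dielectrophile; TiCl4 activates the enone, the allylsilane of 12 attacks C6 through its silyl-bearing terminus C5 (anti SE2', loss of the CH2–SiMe3 group), the titanium enolate expels acetate to give the 2-methylene ketone 13, and the new allylsilane of 13 (C3=C4–C5–Si) then adds through C3 to the exocyclic C2 with loss of the second silyl group, which leaves C4=C5 in place. The closest known reaction types are the Hosomi–Sakurai conjugate allylation of cyclohexenones, the twofold SE2' reaction of 1,3-bis(trimethylsilyl)propene as a 1,3-dianion equivalent, and SN2'/Michael [3+3] annulations of Morita–Baylis–Hillman acetates. Ring A is closed in the second, intramolecular allylation as a 6-endo-trig conjugate addition (both carbons of the acceptor C1=C2 end up in the new ring). C6 is set in the first allylation by axial attack on the enone face opposite to the dioxolane oxygen on C7; C1 is set on work-up by axial protonation of the titanium enolate, which should give the trans ring fusion that is also the thermodynamic one, and the silyl-bearing C5 is only a transient centre. The step needs the first C–C bond to form at C6 and not at C2, which the much higher electrophilicity of the TiCl4-bound enone beta-carbon should secure, and it needs loss of the allylic rather than the C5 silyl group in the first allylation, which the alignment of the CH2–Si bond with the pi system in the SE2' transition state should secure.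

Step 10
Reactants: 14 (3aS,5aS,9aS,9bR)-8-{[(tert-butyldiphenylsilyl)oxy]methyl}-2,2-dimethyl-3a,5a,6,7,9a,9b-hexahydronaphtho[1,2-d][1,3]dioxol-5(4H)-one
Product: 15 tert-butyl{[(3aS,5aS,9aS,9bR)-2,2-dimethyl-5-methylidene-3a,4,5,5a,6,7,9a,9b-octahydronaphtho[1,2-d][1,3]dioxol-8-yl]methoxy}diphenylsilane
Conditions: Cp2TiMe2 (2 equiv), toluene, 70 °C, dark
Reagents that add atoms: dimethyltitanocene Cp2TiMe2, C[Ti](C)(C1C=CC=C1)C1C=CC=C1
Why: Petasis methylenation is non-basic, so the hindered ketone should become the exocyclic methylene (C14) without epimerisation at C1 or beta-elimination of the C8 oxygen.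

Step 11
Reactants: 15 tert-butyl{[(3aS,5aS,9aS,9bR)-2,2-dimethyl-5-methylidene-3a,4,5,5a,6,7,9a,9b-octahydronaphtho[1,2-d][1,3]dioxol-8-yl]methoxy}diphenylsilane
Product: 16 (1S,6S,7R,8S)-7,8-cis-diol (C10=CH2; C4=C5; CH2OTBDPS on C4; both OH on the face of H-6)
Conditions: AcOH/H2O (4:1), 45 °C
Reagents that add atoms: none
Why: Mild aqueous acid hydrolyses the dioxolane (acetal cleavage) while the TBDPS ether and both alkenes should survive.

Step 12
Reactants: 16 (1S,6S,7R,8S)-7,8-cis-diol
Product: 19 (1S,6S,7R,8S)-7,8-epoxide (oxirane on the face of H-6), via cyclic orthoacetate 17 (not isolated), via bromo acetate 18 (not isolated)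
Conditions: MeC(OMe)3, pyridinium p-toluenesulfonate (cat.), CH2Cl2, rt; then AcBr, CH2Cl2, 0 °C; then K2CO3, MeOH, rt
Reagents that add atoms: none
Why: One-pot diol-to-epoxide conversion through the cyclic orthoacetate and its acetoxonium ion: bromide opens it with inversion (trans-diaxially at C7) and methanolysis of the acetate lets the C8 alkoxide displace bromide with a second inversion, so the epoxide lies on the face of the former cis-diol.

Step 13
Reactants: 19 (1S,6S,7R,8S)-7,8-epoxide
Product: 21 (1S,6S,7R,8S)-7-ethynyl-8-ol (ethynyl on C7 trans-diaxial to OH on C8; ethynyl cis to the C6–C5 bond), via silylalkyne 20 (not isolated)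
Conditions: HC≡CSiMe3, n-BuLi, THF, −78 °C; BF3·OEt2, then 19, −78 °C; aq. NH4Cl; then K2CO3, MeOH, rt
Reagents that add atoms: ethynyltrimethylsilane, C#C[Si](C)(C)C
Why: BF3-assisted epoxide opening by a lithium acetylide should follow the Fürst–Plattner rule in the rigid trans-decalin, so the nucleophile enters axially at C7 anti to oxygen and sets C7 cis to the C6–C5 bond and trans to the C8 hydroxyl; methanolysis then removes the alkyne silyl group.

Step 14
Reactants: 22 (4R)-2,2-dimethyl-1,3-dioxolane-4-carbaldehyde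
Product: 23 (4S)-4-ethynyl-2,2-dimethyl-1,3-dioxolane
Conditions: dimethyl (1-diazo-2-oxopropyl)phosphonate, K2CO3, MeOH, 0 °C → rt
Reagents that add atoms: dimethyl (1-diazo-2-oxopropyl)phosphonate, CC(=O)C(=[N+]=[N-])P(=O)(OC)OC
Why: Ohira–Bestmann (Seyferth–Gilbert) homologation converts the aldehyde into the terminal alkyne under conditions mild enough to keep the alpha-alkoxy stereocentre, the only source of the side-chain configuration.

Step 15
Reactants: 23 (4S)-4-ethynyl-2,2-dimethyl-1,3-dioxolane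
Product: 24 methyl 2-[(4S)-2,2-dimethyl-1,3-dioxolan-4-yl]prop-2-enoate
Conditions: CO (20 bar), MeOH, Pd(OAc)2 (1 mol %), 2-(diphenylphosphino)pyridine, CH3SO3H (cat.), 45 °C
Reagents that add atoms: carbon monoxide, [C-]#[O+]; methanol, CO
Why: Palladium-catalysed Markovnikov alkoxycarbonylation of a terminal alkyne places CO on the internal carbon and gives the 2-substituted acrylate.

Step 16
Reactants: 24 methyl 2-[(4S)-2,2-dimethyl-1,3-dioxolan-4-yl]prop-2-enoate
Product: 25 2-[(4S)-2,2-dimethyl-1,3-dioxolan-4-yl]prop-2-enoic acid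
Conditions: LiOH·H2O, THF/H2O, 0 °C; then 1 M HCl to pH 3–4
Reagents that add atoms: lithium hydroxide, [Li+].[OH-]
Why: Saponification of the methyl ester at 0 °C followed by careful acidification should give the acid without opening the acetonide.

Step 17
Reactants: 21 (1S,6S,7R,8S)-7-ethynyl-8-ol; 25 2-[(4S)-2,2-dimethyl-1,3-dioxolan-4-yl]prop-2-enoic acid
Product: 27 C8 ester of 21 (acyl = 2-[(4S)-2,2-dimethyl-1,3-dioxolan-4-yl]prop-2-enoyl), via mixed anhydride 26 (not isolated)
Conditions: 2,4,6-trichlorobenzoyl chloride, Et3N, THF, rt; then 21, DMAP, toluene, rt → 40 °C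
Reagents that add atoms: none
Why: Yamaguchi esterification through the mixed anhydride should acylate the hindered axial C8 hydroxyl, the slim ethynyl neighbour adding little hindrance; no stereocentre is touched.

Step 18
Reactants: 27 C8 ester of 21
Product: 28 2-(trimethylsilyl)ethyl acrylate (C7 now bears C(=CH2)CO2CH2CH2SiMe3)
Conditions: CO (20 bar), Me3SiCH2CH2OH (5 equiv), Pd(OAc)2 (2 mol %), 2-(diphenylphosphino)pyridine, CH3SO3H (cat.), THF, 50 °C
Reagents that add atoms: carbon monoxide, [C-]#[O+]; 2-(trimethylsilyl)ethanol, C[Si](C)(C)CCO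
Why: The same palladium-catalysed Markovnikov alkoxycarbonylation converts the C7 ethynyl group into the 2-substituted acrylate (C11=C13, C12 ester), with an alcohol chosen so that the ester falls to fluoride together with the silyl ether.

Step 19
Reactants: 28 2-(trimethylsilyl)ethyl acrylate
Product: 30 (1S,6S,7R,8S)-8-{[(3S)-3,4-dihydroxy-2-methylidenebutanoyl]oxy}-15-hydroxycadina-4,10(14),11(13)-trien-12-oic acid (target), via acetonide acid 29 (not isolated)
Conditions: Bu4NF, AcOH, THF, 0 °C → rt; then AcOH/H2O (4:1), 35 °C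
Reagents that add atoms: none
Why: Buffered fluoride cleaves the TBDPS ether and the 2-(trimethylsilyl)ethyl ester (beta-elimination), and the aqueous acetic acid then hydrolyses the terminal acetonide under weakly acidic conditions that disfavour lactonisation of the 4-hydroxy ester.

**Compound list**

1 | (1S,2S)-3-bromocyclohexa-3,5-diene-1,2-diol | O[C@H]1C=CC=C(Br)[C@H]1O | starting material
2 | (3aS,7aS)-4-bromo-2,2-dimethyl-3a,7a-dihydro-1,3-benzodioxole | C1=C[C@@H]2OC(C)(C)O[C@@H]2C(Br)=C1 | intermediate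
3 | (3aS,7aS)-4-bromo-2,2-dimethyl-3a,6,7,7a-tetrahydro-1,3-benzodioxole | C1C[C@@H]2OC(C)(C)O[C@@H]2C(Br)=C1 | intermediate
4 | (3aS,7aR)-2,2-dimethyl-3a,4,5,7a-tetrahydro-1,3-benzodioxole | C1C[C@@H]2OC(C)(C)O[C@@H]2C=C1 | intermediate
5 | (3aS,7aR)-2,2-dimethyl-3a,7a-dihydro-1,3-benzodioxol-5(4H)-one [(4R,5S)-4,5-(isopropylidenedioxy)cyclohex-2-en-1-one] | O=C1C[C@@H]2OC(C)(C)O[C@@H]2C=C1 | intermediate
6 | (3aS,7aR)-6-(hydroxymethyl)-2,2-dimethyl-3a,7a-dihydro-1,3-benzodioxol-5(4H)-one | O=C1C[C@@H]2OC(C)(C)O[C@@H]2C=C1CO | intermediate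
7 | [(3aS,7aR)-2,2-dimethyl-5-oxo-3a,4,5,7a-tetrahydro-1,3-benzodioxol-6-yl]methyl acetate | O=C1C[C@@H]2OC(C)(C)O[C@@H]2C=C1COC(C)=O | intermediate
8 | 3-(trimethylsilyl)prop-2-yn-1-ol | C[Si](C)(C)C#CCO | starting material
9 | (trimethylsilyl)methylmagnesium chloride | C[Si](C)(C)C[Mg]Cl | starting material
10 | cyclic alkenylmagnesium alkoxide (oxamagnesacyclopentene) from anti-carbomagnesiation of 8 | C[Si](C)(C)CC1=C([Si](C)(C)C)[Mg]OC1 | intermediate
11 | (Z)-3-(trimethylsilyl)-2-[(trimethylsilyl)methyl]prop-2-en-1-ol | C[Si](C)(C)/C=C(/CO)C[Si](C)(C)C | intermediate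
12 | (Z)-tert-butyl({3-(trimethylsilyl)-2-[(trimethylsilyl)methyl]prop-2-en-1-yl}oxy)diphenylsilane | C[Si](C)(C)/C=C(/CO[Si](c1ccccc1)(c1ccccc1)C(C)(C)C)C[Si](C)(C)C | intermediate
13 | 2-methylene ketone carrying on C6 (anti to the dioxolane) the 1-(trimethylsilyl)-2-(silyloxymethyl)allyl group; C5 configuration undefined | O=C1C[C@@H]2OC(C)(C)O[C@@H]2[C@@H](C([Si](C)(C)C)C(=C)CO[Si](c3ccccc3)(c3ccccc3)C(C)(C)C)C1=C | intermediate
14 | (3aS,5aS,9aS,9bR)-8-{[(tert-butyldiphenylsilyl)oxy]methyl}-2,2-dimethyl-3a,5a,6,7,9a,9b-hexahydronaphtho[1,2-d][1,3]dioxol-5(4H)-one (C10 ketone, trans ring fusion, dioxolane on the face of H-6) | O=C1C[C@@H]2OC(C)(C)O[C@@H]2[C@H]3C=C(CO[Si](c4ccccc4)(c4ccccc4)C(C)(C)C)CC[C@@H]31 | intermediate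
15 | tert-butyl{[(3aS,5aS,9aS,9bR)-2,2-dimethyl-5-methylidene-3a,4,5,5a,6,7,9a,9b-octahydronaphtho[1,2-d][1,3]dioxol-8-yl]methoxy}diphenylsilane | C=C1C[C@@H]2OC(C)(C)O[C@@H]2[C@H]3C=C(CO[Si](c4ccccc4)(c4ccccc4)C(C)(C)C)CC[C@@H]31 | intermediate
16 | (1S,6S,7R,8S)-7,8-cis-diol (cadinane locants): trans-decalin with C10=CH2, C4=C5, CH2OTBDPS on C4, both OH on the face of H-6 | C=C1C[C@H](O)[C@H](O)[C@H]2C=C(CO[Si](c3ccccc3)(c3ccccc3)C(C)(C)C)CC[C@@H]21 | intermediate
17 | cyclic methyl orthoacetate of 16 (2-methoxy-2-methyl-1,3-dioxolane, orthoester carbon unassigned) | C=C1C[C@@H]2OC(C)(OC)O[C@@H]2[C@H]3C=C(CO[Si](c4ccccc4)(c4ccccc4)C(C)(C)C)CC[C@@H]31 | intermediate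
18 | (1S,6S,7S,8S)-7-bromo-8-acetate (bromine and acetoxy trans-diaxial) | C=C1C[C@H](OC(C)=O)[C@@H](Br)[C@H]2C=C(CO[Si](c3ccccc3)(c3ccccc3)C(C)(C)C)CC[C@@H]21 | intermediate
19 | (1S,6S,7R,8S)-7,8-epoxide, oxirane on the face of H-6 | C=C1C[C@@H]2O[C@@H]2[C@H]3C=C(CO[Si](c4ccccc4)(c4ccccc4)C(C)(C)C)CC[C@@H]31 | intermediate
20 | (1S,6S,7R,8S)-7-[(trimethylsilyl)ethynyl]-8-ol | C[Si](C)(C)C#C[C@H]1[C@H]2C=C(CO[Si](c3ccccc3)(c3ccccc3)C(C)(C)C)CC[C@@H]2C(=C)C[C@@H]1O | intermediate
21 | (1S,6S,7R,8S)-7-ethynyl-8-ol (ethynyl and OH trans-diaxial, ethynyl cis to the C6–C5 bond) | C#C[C@H]1[C@H]2C=C(CO[Si](c3ccccc3)(c3ccccc3)C(C)(C)C)CC[C@@H]2C(=C)C[C@@H]1O | intermediate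
22 | (4R)-2,2-dimethyl-1,3-dioxolane-4-carbaldehyde (D-glyceraldehyde acetonide) | O=C[C@H]1COC(C)(C)O1 | starting material
23 | (4S)-4-ethynyl-2,2-dimethyl-1,3-dioxolane | C#C[C@H]1COC(C)(C)O1 | intermediate
24 | methyl 2-[(4S)-2,2-dimethyl-1,3-dioxolan-4-yl]prop-2-enoate | COC(=O)C(=C)[C@H]1COC(C)(C)O1 | intermediate
25 | 2-[(4S)-2,2-dimethyl-1,3-dioxolan-4-yl]prop-2-enoic acid | OC(=O)C(=C)[C@H]1COC(C)(C)O1 | intermediate
26 | mixed anhydride of 25 with 2,4,6-trichlorobenzoic acid | O=C(OC(=O)c1c(Cl)cc(Cl)cc1Cl)C(=C)[C@H]1COC(C)(C)O1 | intermediate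
27 | ester of 21 (C8–O) with acid 25 | C#C[C@H]1[C@H]2C=C(CO[Si](c3ccccc3)(c3ccccc3)C(C)(C)C)CC[C@@H]2C(=C)C[C@@H]1OC(=O)C(=C)[C@H]1COC(C)(C)O1 | intermediate
28 | 2-(trimethylsilyl)ethyl ester of the C12 acid (C15 OTBDPS, side-chain acetonide) | C=C(C(=O)OCC[Si](C)(C)C)[C@H]1[C@H]2C=C(CO[Si](c3ccccc3)(c3ccccc3)C(C)(C)C)CC[C@@H]2C(=C)C[C@@H]1OC(=O)C(=C)[C@H]1COC(C)(C)O1 | intermediate
29 | C12 acid, C15 alcohol, side-chain acetonide | C=C(C(=O)O)[C@H]1[C@H]2C=C(CO)CC[C@@H]2C(=C)C[C@@H]1OC(=O)C(=C)[C@H]1COC(C)(C)O1 | intermediate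
30 | (1S,6S,7R,8S)-8-{[(3S)-3,4-dihydroxy-2-methylidenebutanoyl]oxy}-15-hydroxycadina-4,10(14),11(13)-trien-12-oic acid (CNP0460913.4) | C=C(C(=O)O)[C@H]1[C@H]2C=C(CO)CC[C@@H]2C(=C)C[C@@H]1OC(=O)C(=C)[C@H](O)CO | target

**Step count and risk**

Total step count: 19. Longest linear sequence: 14 steps (steps 1–6, 9–13, 17–19).

Steps most likely to fail:

1. Step 9 (proposed new method). What may go wrong: protodesilylation of the intermediate allylsilane before ring closure; loss of the C5 silyl group instead of the allylic one in the first allylation; first attack at C2 instead of C6, which would give the ring A regioisomer; cleavage of the acetonide by TiCl4. The fallback sets out from 7 and returns at 14 using known reactions. Compound 7 would be treated with vinylmagnesium bromide and CuBr·SMe2 (cat.) in THF at −78 °C (SN2' addition–elimination anti to the dioxolane) to give the 3-vinyl-2-methylene ketone F1. The allylsilane tert-butyl({2-[(trimethylsilyl)methyl]prop-2-en-1-yl}oxy)diphenylsilane F2 would be made from commercial 2-[(trimethylsilyl)methyl]prop-2-en-1-ol with t-BuPh2SiCl and imidazole. F2 would add to the exocyclic enone of F1 (TiCl4, CH2Cl2, −78 °C, Hosomi–Sakurai conjugate allylation) to give the diene ketone F3. Ring-closing metathesis of F3 (second-generation Grubbs catalyst, CH2Cl2, 40 °C) would form C4=C5 and give 14.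

2. Step 12. What may go wrong: bromide may open the acetoxonium ion at C8 instead of C7, giving a trans-diequatorial bromo acetate that closes only slowly in the rigid trans-decalin; HBr traces may add to the exocyclic methylene. The fallback sets out from 16 and returns at 19. The equatorial C7 hydroxyl would be triflated selectively (Tf2O, pyridine, CH2Cl2, −30 °C) to give the 7-triflate-8-ol F4. Bromide displacement with inversion (Bu4NBr, toluene, rt) would give the trans-diaxial 7-bromo-8-ol F5, and K2CO3 in MeOH would close it to 19.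

3. Step 13. What may go wrong: Lewis acid-induced rearrangement of the epoxide to a ketone, or slow attack at the hindered C7 next to the ring fusion. The fallback sets out from 16 and returns at 21 without an epoxide or a Lewis acid. Diol 16 would be converted into the cyclic sulfate F6 (1,1'-sulfonyldiimidazole, NaH, THF, 0 °C; no ruthenium oxidant, so the alkenes are safe). Lithium (trimethylsilyl)acetylide (THF, −78 → 0 °C) would open F6 trans-diaxially at C7 to give the sulfate half-ester F7. Hydrolysis (cat. H2SO4, H2O, THF) would give 20, and K2CO3 in MeOH would give 21.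

Further compounds
F1 | step 9 | (3aS,7aR)-2,2-dimethyl-6-methylidene-7-vinyl-tetrahydro-1,3-benzodioxol-5-one (3-vinyl-2-methylene ketone, vinyl anti to the dioxolane) | O=C1C[C@@H]2OC(C)(C)O[C@@H]2[C@@H](C=C)C1=C
F2 | step 9 | tert-butyl({2-[(trimethylsilyl)methyl]prop-2-en-1-yl}oxy)diphenylsilane | C=C(C[Si](C)(C)C)CO[Si](c1ccccc1)(c1ccccc1)C(C)(C)C
F3 | step 9 | diene ketone: C6 vinyl and C1 4-(silyloxymethyl)pent-4-enyl chain trans on the dioxolane-fused cyclohexanone | O=C1C[C@@H]2OC(C)(C)O[C@@H]2[C@@H](C=C)[C@@H]1CCC(=C)CO[Si](c1ccccc1)(c1ccccc1)C(C)(C)C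
F4 | step 12 | (1S,6S,7R,8S)-7-trifluoromethanesulfonate of diol 16 | C=C1C[C@H](O)[C@H](OS(=O)(=O)C(F)(F)F)[C@H]2C=C(CO[Si](c3ccccc3)(c3ccccc3)C(C)(C)C)CC[C@@H]21
F5 | step 12 | (1S,6S,7S,8S)-7-bromo-8-ol (trans-diaxial bromohydrin) | C=C1C[C@H](O)[C@@H](Br)[C@H]2C=C(CO[Si](c3ccccc3)(c3ccccc3)C(C)(C)C)CC[C@@H]21
F6 | step 13 | 7,8-cyclic sulfate of diol 16 | C=C1C[C@@H]2OS(=O)(=O)O[C@@H]2[C@H]3C=C(CO[Si](c4ccccc4)(c4ccccc4)C(C)(C)C)CC[C@@H]31
F7 | step 13 | hydrogen sulfate ester (C8–OSO3H) of silylalkyne 20 | C[Si](C)(C)C#C[C@H]1[C@H]2C=C(CO[Si](c3ccccc3)(c3ccccc3)C(C)(C)C)CC[C@@H]2C(=C)C[C@@H]1OS(=O)(=O)O
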